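**Retrosynthetic overview** (labdane numbering: ring A = C1–C5 + C10, ring B = C5–C10, side chain C11–C15 on C9, C17 = the CH2OH carbon on C8)
1. 22 ⇐ C17 by Stille coupling on the C7=C8 enol triflate of a C8 ketone; C5–H by hydrogenation of C5=C6; C3–OH by hydride reduction of a C3 ketone (14).
2. Ring A is closed last (14 ⇐ 13) at C4–C5: palladium-catalysed intramolecular alkenylation of the C4 enolate of a C10-tethered isopropyl ketone by the C5 enol triflate of ring B.
3. Enabling feature: in ring B, C5 lies between quaternary C10 and C6, so its enol triflate can only be C5=C6; C4 is the only enolisable carbon that can reach C5 (C2 would close a four-ring) and already carries both methyl groups.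
4. Ring B is bought as quinone monoketal 4: asymmetric copper-catalysed 1,4-addition brings C11–C15 to C9; methylation, then Michael addition anti to the C9 chain, builds quaternary C10.
5. Order of rings: B (from 4), then A (step 8).

Key step: step 8

Assumption: the (R,S,S)-phosphoramidite is taken to give the 1S adduct 6; if the sense of induction is the opposite, the enantiomeric ligand is used.
Assumption: the C10 epimers of 8 and the carbinol epimers of 12 are carried on as mixtures, because both centres are reset (steps 5 and 7).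

Step 1
Reactants: 1 (3R)-5-methoxy-3-methyl-5-oxopentanoic acid
Product: 2 methyl (3R)-5-hydroxy-3-methylpentanoate
Conditions: BH3·SMe2, THF, 0 °C to rt; MeOH quench
Reagents that add atoms: none
Why: Chemoselective borane reduction takes the carboxylic acid much faster than the methyl ester and leaves the C13 stereocentre untouched.

Step 2
Reactants: 2 methyl (3R)-5-hydroxy-3-methylpentanoate
Product: 3 methyl (3S)-5-iodo-3-methylpentanoate
Conditions: I2, PPh3, imidazole, CH2Cl2, 0 °C
Reagents that add atoms: iodine, II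
Why: Appel-type iodination converts the primary alcohol into the iodide by SN2 displacement of the oxyphosphonium group, remote from the stereocentre (the descriptor changes only through priorities).

Step 3
Reactants: 3 methyl (3S)-5-iodo-3-methylpentanoate; 4 4,4-dimethoxycyclohexa-2,5-dien-1-one
Product: 6 methyl (3R)-5-[(1S)-2,2-dimethoxy-5-oxocyclohex-3-en-1-yl]-3-methylpentanoate, via dialkylzinc 5 (not isolated)
Conditions: 3, Et2Zn (neat), 50 °C, then evaporation; 4, Cu(OTf)2 (2 mol %), (R,S,S)-phosphoramidite [(R)-BINOL, bis((S)-1-phenylethyl)amine] (4 mol %), toluene, −25 °C; aq. NH4Cl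
Reagents that add atoms: none
Why: Iodine–zinc exchange gives an ester-tolerant dialkylzinc, and copper/phosphoramidite-catalysed asymmetric conjugate addition desymmetrises the quinone monoketal, the ligand selecting one enantiotopic face and so setting C9, while the more hindered product enone should not add a second time.

Step 4
Reactants: 6 methyl (3R)-5-[(1S)-2,2-dimethoxy-5-oxocyclohex-3-en-1-yl]-3-methylpentanoate
Product: 8 methyl (3R)-5-[(1S,6S)-2,2-dimethoxy-6-methyl-5-oxocyclohex-3-en-1-yl]-3-methylpentanoate (trans isomer, minor C10 epimer carried along), via lithium dienolate 7 (not isolated)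
Conditions: LiHMDS, THF, −78 °C; MeI, −78 to −20 °C
Reagents that add atoms: iodomethane, CI
Why: Enolate alkylation is regiospecific because C10 is the only enolisable position of the cross-conjugated enone (C8 is a ketal carbon), and the ketone is deprotonated in preference to the less acidic ester.

Step 5
Reactants: 8 methyl (3R)-5-[(1S,6S)-2,2-dimethoxy-6-methyl-5-oxocyclohex-3-en-1-yl]-3-methylpentanoate; 9 4-methylpent-1-en-3-one (isopropyl vinyl ketone)
Product: 10 methyl (3R)-5-[(1S,6S)-2,2-dimethoxy-6-methyl-6-(4-methyl-3-oxopentyl)-5-oxocyclohex-3-en-1-yl]-3-methylpentanoate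
Conditions: t-BuOK (cat.), t-BuOH/THF, 0 °C
Reagents that add atoms: none
Why: Base-catalysed Michael addition of the C10 dienolate to the vinyl ketone builds quaternary C10, the acceptor entering anti to the neighbouring C9 chain so that the C10 methyl ends cis to it.

Step 6
Reactants: 10 methyl (3R)-5-[(1S,6S)-2,2-dimethoxy-6-methyl-6-(4-methyl-3-oxopentyl)-5-oxocyclohex-3-en-1-yl]-3-methylpentanoate
Product: 12 methyl (3R)-5-[(1S,6S)-6-(3-hydroxy-4-methylpentyl)-2,2-dimethoxy-6-methyl-5-{[(trifluoromethyl)sulfonyl]oxy}cyclohex-4-en-1-yl]-3-methylpentanoate (both carbinol epimers), via dilithium enolate alkoxide 11 (not isolated)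
Conditions: L-Selectride (2.3 equiv), THF, −78 °C; PhNTf2, −78 to 0 °C
Reagents that add atoms: N-phenylbis(trifluoromethanesulfonimide), O=S(=O)(N(c1ccccc1)S(=O)(=O)C(F)(F)F)C(F)(F)F
Why: Conjugate hydride reduction of the β-unsubstituted enone (its carbonyl is shielded by quaternary C10) gives the C5=C6 enolate regiospecifically, and O-triflation traps it while the hindered borate-bound chain alkoxide, formed by concurrent ketone reduction, should stay untouched.

Step 7
Reactants: 12 methyl (3R)-5-[(1S,6S)-6-(3-hydroxy-4-methylpentyl)-2,2-dimethoxy-6-methyl-5-{[(trifluoromethyl)sulfonyl]oxy}cyclohex-4-en-1-yl]-3-methylpentanoate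
Product: 13 methyl (3R)-5-[(1S,6S)-2,2-dimethoxy-6-methyl-6-(4-methyl-3-oxopentyl)-5-{[(trifluoromethyl)sulfonyl]oxy}cyclohex-4-en-1-yl]-3-methylpentanoate
Conditions: Dess–Martin periodinane, NaHCO3, CH2Cl2, rt
Reagents that add atoms: none
Why: Dess–Martin oxidation returns the chain alcohol to the isopropyl ketone under neutral conditions that spare the enol triflate, ketal and ester, and merges both carbinol epimers.

Step 8
Reactants: 13 methyl (3R)-5-[(1S,6S)-2,2-dimethoxy-6-methyl-6-(4-methyl-3-oxopentyl)-5-{[(trifluoromethyl)sulfonyl]oxy}cyclohex-4-en-1-yl]-3-methylpentanoate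
Product: 14 methyl (3R)-5-[(1S,8aS)-2,2-dimethoxy-5,5,8a-trimethyl-6-oxo-1,2,3,5,6,7,8,8a-octahydronaphthalen-1-yl]-3-methylpentanoate
Conditions: Pd2(dba)3 (5 mol %), Xantphos (12 mol %), K3PO4, toluene, 90 °C
Reagents that add atoms: none
Why: Zerovalent palladium inserts into the C5–O bond of the enol triflate, phosphate generates the ketone enolates, and the C4 enolate displaces triflate on palladium to give a seven-membered C-bound palladium enolate whose C(sp3)–C(sp2) reductive elimination forms the C4–C5 bond. The closest known reaction type is the palladium-catalysed intramolecular α-alkenylation (and α-arylation) of ketone enolates, which is established for building quaternary α-carbons from isopropyl ketones. Ring A closes as a six-membered ring by reductive elimination, endo with respect to the enolate (C3 and C4 both end in the ring), and the C2 enolate cannot compete because it would have to close a four-membered ring. No stereocentre is formed: C4 becomes quaternary with two like methyl groups and C5 stays trigonal (C5=C6) on purpose, because a bond made to C5 on a π-face of ring B from the C10 tether would be expected to enter anti to the C10 methyl and give the cis-decalin, whereas here the C5 hydrogen is added later from the face away from the C10 and axial C4 methyl groups. The step needs C- over O-alkenylation and tolerance of the side-chain ester; the soft palladium C-enolate and the weak base K3PO4, which should not enolise the ester appreciably, are relied on for both.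

Step 9
Reactants: 14 methyl (3R)-5-[(1S,8aS)-2,2-dimethoxy-5,5,8a-trimethyl-6-oxo-1,2,3,5,6,7,8,8a-octahydronaphthalen-1-yl]-3-methylpentanoate
Product: 15 methyl (3R)-5-[(1S,6R,8aS)-6-hydroxy-2,2-dimethoxy-5,5,8a-trimethyl-1,2,3,5,6,7,8,8a-octahydronaphthalen-1-yl]-3-methylpentanoate
Conditions: NaBH4, MeOH, 0 °C
Reagents that add atoms: none
Why: Hydride reduction of the 4,4-dimethyl-3-ketone should proceed by axial attack on the face away from the C10 methyl to give the equatorial C3 alcohol, cis to the C10 methyl, and the ester is not reduced.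

Step 10
Reactants: 15 methyl (3R)-5-[(1S,6R,8aS)-6-hydroxy-2,2-dimethoxy-5,5,8a-trimethyl-1,2,3,5,6,7,8,8a-octahydronaphthalen-1-yl]-3-methylpentanoate
Product: 16 methyl (3R)-5-[(1S,6R,8aS)-6-{[tert-butyl(dimethyl)silyl]oxy}-2,2-dimethoxy-5,5,8a-trimethyl-1,2,3,5,6,7,8,8a-octahydronaphthalen-1-yl]-3-methylpentanoate
Conditions: TBSOTf, 2,6-lutidine, CH2Cl2, 0 °C
Reagents that add atoms: tert-butyldimethylsilyl trifluoromethanesulfonate, CC(C)(C)[Si](C)(C)OS(=O)(=O)C(F)(F)F
Why: Silylation with the silyl triflate protects the hindered secondary alcohol for the later enolate chemistry, and the lutidine buffer spares the ketal.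

Step 11
Reactants: 16 methyl (3R)-5-[(1S,6R,8aS)-6-{[tert-butyl(dimethyl)silyl]oxy}-2,2-dimethoxy-5,5,8a-trimethyl-1,2,3,5,6,7,8,8a-octahydronaphthalen-1-yl]-3-methylpentanoate
Product: 17 methyl (3R)-5-[(1S,4aS,6R,8aR)-6-{[tert-butyl(dimethyl)silyl]oxy}-2,2-dimethoxy-5,5,8a-trimethyldecahydronaphthalen-1-yl]-3-methylpentanoate
Conditions: H2 (4 atm), PtO2, EtOAc, rt
Reagents that add atoms: none
Why: Heterogeneous hydrogenation should deliver hydrogen to C5=C6 from the face away from the C10 methyl and the axial C4 methyl, setting C5–H trans to the angular methyl (trans-decalin), as with 4,4-dimethyl-5-ene steroids.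

Step 12
Reactants: 17 methyl (3R)-5-[(1S,4aS,6R,8aR)-6-{[tert-butyl(dimethyl)silyl]oxy}-2,2-dimethoxy-5,5,8a-trimethyldecahydronaphthalen-1-yl]-3-methylpentanoate
Product: 18 methyl (3R)-5-[(1S,4aS,6R,8aR)-6-{[tert-butyl(dimethyl)silyl]oxy}-5,5,8a-trimethyl-2-oxodecahydronaphthalen-1-yl]-3-methylpentanoate
Conditions: PPTS, acetone/H2O, 40 °C
Reagents that add atoms: water, O
Why: Mild acid-catalysed ketal hydrolysis unmasks the C8 ketone while the hindered silyl ether and the ester survive, and C9, now epimerisable, already has the thermodynamically preferred equatorial side chain.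

Step 13
Reactants: 18 methyl (3R)-5-[(1S,4aS,6R,8aR)-6-{[tert-butyl(dimethyl)silyl]oxy}-5,5,8a-trimethyl-2-oxodecahydronaphthalen-1-yl]-3-methylpentanoate
Product: 20 methyl (3R)-5-[(1S,4aS,6R,8aR)-6-{[tert-butyl(dimethyl)silyl]oxy}-5,5,8a-trimethyl-2-{[(trifluoromethyl)sulfonyl]oxy}-1,4,4a,5,6,7,8,8a-octahydronaphthalen-1-yl]-3-methylpentanoate, via potassium enolate 19 (not isolated)
Conditions: KHMDS, THF, −78 °C; PhNTf2
Reagents that add atoms: N-phenylbis(trifluoromethanesulfonimide), O=S(=O)(N(c1ccccc1)S(=O)(=O)C(F)(F)F)C(F)(F)F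
Why: Kinetic deprotonation should occur at the C7 methylene and not at the hindered C9 methine next to quaternary C10, so enolate O-triflation gives the C7=C8 enol triflate without touching C9.

Step 14
Reactants: 20 methyl (3R)-5-[(1S,4aS,6R,8aR)-6-{[tert-butyl(dimethyl)silyl]oxy}-5,5,8a-trimethyl-2-{[(trifluoromethyl)sulfonyl]oxy}-1,4,4a,5,6,7,8,8a-octahydronaphthalen-1-yl]-3-methylpentanoate
Product: 21 methyl (3R)-5-[(1S,4aS,6R,8aS)-6-{[tert-butyl(dimethyl)silyl]oxy}-2-(hydroxymethyl)-5,5,8a-trimethyl-1,4,4a,5,6,7,8,8a-octahydronaphthalen-1-yl]-3-methylpentanoate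
Conditions: Bu3SnCH2OH, Pd(PPh3)4, LiCl, 1,4-dioxane, 100 °C
Reagents that add atoms: (tributylstannyl)methanol, CCCC[Sn](CCCC)(CCCC)CO
Why: Stille coupling of the enol triflate transfers the hydroxymethyl group to C8 with the double bond fixed at C7=C8, so C17 arrives at the alcohol oxidation level and the side-chain ester is never exposed to a reductant.

Step 15
Reactants: 21 methyl (3R)-5-[(1S,4aS,6R,8aS)-6-{[tert-butyl(dimethyl)silyl]oxy}-2-(hydroxymethyl)-5,5,8a-trimethyl-1,4,4a,5,6,7,8,8a-octahydronaphthalen-1-yl]-3-methylpentanoate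
Product: 22 methyl (3R)-5-[(1S,4aS,6R,8aS)-6-hydroxy-2-(hydroxymethyl)-5,5,8a-trimethyl-1,4,4a,5,6,7,8,8a-octahydronaphthalen-1-yl]-3-methylpentanoate
Conditions: TBAF, THF, rt to 40 °C
Reagents that add atoms: none
Why: Fluoride-mediated desilylation frees the C3 hydroxyl without affecting the methyl ester or the allylic alcohol.

**Compound list**
1 | (3R)-5-methoxy-3-methyl-5-oxopentanoic acid (methyl hydrogen (R)-3-methylglutarate) | COC(=O)C[C@H](C)CC(=O)O | starting material
2 | methyl (3R)-5-hydroxy-3-methylpentanoate | COC(=O)C[C@H](C)CCO | intermediate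
3 | methyl (3S)-5-iodo-3-methylpentanoate | COC(=O)C[C@H](C)CCI | intermediate
4 | 4,4-dimethoxycyclohexa-2,5-dien-1-one | COC1(OC)C=CC(=O)C=C1 | starting material
5 | bis[(3S)-5-methoxy-3-methyl-5-oxopentyl]zinc | COC(=O)C[C@H](C)CC[Zn]CC[C@@H](C)CC(=O)OC | intermediate
6 | methyl (3R)-5-[(1S)-2,2-dimethoxy-5-oxocyclohex-3-en-1-yl]-3-methylpentanoate | COC(=O)C[C@H](C)CC[C@@H]1C(OC)(OC)C=CC(=O)C1 | intermediate
7 | lithium dienolate of 6 (O–Li on C5, C5=C10) | COC(=O)C[C@H](C)CC[C@@H]1C(OC)(OC)C=CC(O[Li])=C1 | intermediate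
8 | methyl (3R)-5-[(1S,6S)-2,2-dimethoxy-6-methyl-5-oxocyclohex-3-en-1-yl]-3-methylpentanoate (trans isomer shown) | COC(=O)C[C@H](C)CC[C@@H]1C(OC)(OC)C=CC(=O)[C@H]1C | intermediate
9 | 4-methylpent-1-en-3-one | CC(C)C(=O)C=C | starting material
10 | methyl (3R)-5-[(1S,6S)-2,2-dimethoxy-6-methyl-6-(4-methyl-3-oxopentyl)-5-oxocyclohex-3-en-1-yl]-3-methylpentanoate | COC(=O)C[C@H](C)CC[C@@H]1C(OC)(OC)C=CC(=O)[C@@]1(C)CCC(=O)C(C)C | intermediate
11 | dilithium enolate alkoxide from 10 (O–Li on C5 with C5=C6, O–Li on C3) | COC(=O)C[C@H](C)CC[C@@H]1C(OC)(OC)CC=C(O[Li])[C@@]1(C)CCC(O[Li])C(C)C | intermediate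
12 | methyl (3R)-5-[(1S,6S)-6-(3-hydroxy-4-methylpentyl)-2,2-dimethoxy-6-methyl-5-{[(trifluoromethyl)sulfonyl]oxy}cyclohex-4-en-1-yl]-3-methylpentanoate (carbinol epimers) | COC(=O)C[C@H](C)CC[C@@H]1C(OC)(OC)CC=C(OS(=O)(=O)C(F)(F)F)[C@@]1(C)CCC(O)C(C)C | intermediate
13 | methyl (3R)-5-[(1S,6S)-2,2-dimethoxy-6-methyl-6-(4-methyl-3-oxopentyl)-5-{[(trifluoromethyl)sulfonyl]oxy}cyclohex-4-en-1-yl]-3-methylpentanoate | COC(=O)C[C@H](C)CC[C@@H]1C(OC)(OC)CC=C(OS(=O)(=O)C(F)(F)F)[C@@]1(C)CCC(=O)C(C)C | intermediate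
14 | methyl (3R)-5-[(1S,8aS)-2,2-dimethoxy-5,5,8a-trimethyl-6-oxo-1,2,3,5,6,7,8,8a-octahydronaphthalen-1-yl]-3-methylpentanoate | COC(=O)C[C@H](C)CC[C@@H]1C(OC)(OC)CC=C2C(C)(C)C(=O)CC[C@@]12C | intermediate
15 | methyl (3R)-5-[(1S,6R,8aS)-6-hydroxy-2,2-dimethoxy-5,5,8a-trimethyl-1,2,3,5,6,7,8,8a-octahydronaphthalen-1-yl]-3-methylpentanoate | COC(=O)C[C@H](C)CC[C@@H]1C(OC)(OC)CC=C2C(C)(C)[C@H](O)CC[C@@]12C | intermediate
16 | methyl (3R)-5-[(1S,6R,8aS)-6-{[tert-butyl(dimethyl)silyl]oxy}-2,2-dimethoxy-5,5,8a-trimethyl-1,2,3,5,6,7,8,8a-octahydronaphthalen-1-yl]-3-methylpentanoate | COC(=O)C[C@H](C)CC[C@@H]1C(OC)(OC)CC=C2C(C)(C)[C@H](O[Si](C)(C)C(C)(C)C)CC[C@@]12C | intermediate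
17 | methyl (3R)-5-[(1S,4aS,6R,8aR)-6-{[tert-butyl(dimethyl)silyl]oxy}-2,2-dimethoxy-5,5,8a-trimethyldecahydronaphthalen-1-yl]-3-methylpentanoate | COC(=O)C[C@H](C)CC[C@@H]1C(OC)(OC)CC[C@@H]2C(C)(C)[C@H](O[Si](C)(C)C(C)(C)C)CC[C@@]12C | intermediate
18 | methyl (3R)-5-[(1S,4aS,6R,8aR)-6-{[tert-butyl(dimethyl)silyl]oxy}-5,5,8a-trimethyl-2-oxodecahydronaphthalen-1-yl]-3-methylpentanoate | COC(=O)C[C@H](C)CC[C@@H]1C(=O)CC[C@@H]2C(C)(C)[C@H](O[Si](C)(C)C(C)(C)C)CC[C@@]12C | intermediate
19 | potassium enolate of 18 (O–K on C8, C7=C8) | COC(=O)C[C@H](C)CC[C@@H]1C(O[K])=CC[C@@H]2C(C)(C)[C@H](O[Si](C)(C)C(C)(C)C)CC[C@@]12C | intermediate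
20 | methyl (3R)-5-[(1S,4aS,6R,8aR)-6-{[tert-butyl(dimethyl)silyl]oxy}-5,5,8a-trimethyl-2-{[(trifluoromethyl)sulfonyl]oxy}-1,4,4a,5,6,7,8,8a-octahydronaphthalen-1-yl]-3-methylpentanoate | COC(=O)C[C@H](C)CC[C@@H]1C(OS(=O)(=O)C(F)(F)F)=CC[C@@H]2C(C)(C)[C@H](O[Si](C)(C)C(C)(C)C)CC[C@@]12C | intermediate
21 | methyl (3R)-5-[(1S,4aS,6R,8aS)-6-{[tert-butyl(dimethyl)silyl]oxy}-2-(hydroxymethyl)-5,5,8a-trimethyl-1,4,4a,5,6,7,8,8a-octahydronaphthalen-1-yl]-3-methylpentanoate | COC(=O)C[C@H](C)CC[C@@H]1C(CO)=CC[C@@H]2C(C)(C)[C@H](O[Si](C)(C)C(C)(C)C)CC[C@@]12C | intermediate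
22 | methyl (3R)-5-[(1S,4aS,6R,8aS)-6-hydroxy-2-(hydroxymethyl)-5,5,8a-trimethyl-1,4,4a,5,6,7,8,8a-octahydronaphthalen-1-yl]-3-methylpentanoate | COC(=O)C[C@H](C)CC[C@@H]1C(CO)=CC[C@@H]2C(C)(C)[C@H](O)CC[C@@]12C | target

Total step count: 15. Longest linear sequence: 15 steps (1 to 22; 4 and 9 enter as purchased materials).

**Steps most likely to fail**

Step 8 (key step). Reductive elimination at the crowded C4–C5 junction may be slower than loss of the triflate by protonation, β-hydride loss from the palladium enolate, or O-alkenylation. The fallback closes ring A by aldol condensation and sets out from 8. Hydrogenation (H2, Pd/C, EtOAc) should give methyl (3R)-5-[(1S,6S)-2,2-dimethoxy-6-methyl-5-oxocyclohexyl]-3-methylpentanoate F1. Robinson annulation of F1 with ethyl vinyl ketone (NaOMe, MeOH, 0 °C then reflux; Michael addition at the more substituted C10 anti to the C9 chain, then aldol condensation of C4 onto C5) should give methyl (3R)-5-[(1S,8aS)-2,2-dimethoxy-5,8a-dimethyl-6-oxo-1,2,3,4,6,7,8,8a-octahydronaphthalen-1-yl]-3-methylpentanoate F2. Deconjugative methylation of F2 (t-BuOK, MeI, t-BuOH) puts the second methyl on C4 and moves the double bond to C5=C6, which is 14, where the route is rejoined.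

Step 5. The chain enolate formed after the first addition may add again to C7 of the ring enone (double Michael addition to a bicyclo[2.2.2]octane), or the vinyl ketone may polymerise before the hindered C10 reacts. The fallback builds quaternary C10 by alkylation and sets out from 8. Allylation (LiHMDS, allyl bromide, THF, −78 °C, allyl anti to the C9 chain) should give methyl (3R)-5-[(1S,6S)-2,2-dimethoxy-6-methyl-5-oxo-6-(prop-2-en-1-yl)cyclohex-3-en-1-yl]-3-methylpentanoate F3. Conjugate reduction and triflation (L-Selectride, then PhNTf2) should give methyl (3R)-5-[(1S,6S)-2,2-dimethoxy-6-methyl-6-(prop-2-en-1-yl)-5-{[(trifluoromethyl)sulfonyl]oxy}cyclohex-4-en-1-yl]-3-methylpentanoate F4. Hydroboration of the terminal alkene (9-BBN, then NaBO3) should give methyl (3R)-5-[(1S,6S)-6-(3-hydroxypropyl)-2,2-dimethoxy-6-methyl-5-{[(trifluoromethyl)sulfonyl]oxy}cyclohex-4-en-1-yl]-3-methylpentanoate F5. Dess–Martin oxidation should give methyl (3R)-5-[(1S,6S)-2,2-dimethoxy-6-methyl-6-(3-oxopropyl)-5-{[(trifluoromethyl)sulfonyl]oxy}cyclohex-4-en-1-yl]-3-methylpentanoate F6. Addition of isopropylmagnesium chloride (THF, −78 °C, aldehyde before ester) gives 12, where the route is rejoined.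

Step 13. Enolisation may go partly toward C9 (wrong enol triflate and epimerisation of C9), or deprotonation of the hindered ketone may be incomplete. The fallback brings in C17 by olefination and sets out from 18. Wittig methylenation (Ph3P=CH2, THF) should give methyl (3R)-5-[(1R,4aS,6R,8aS)-6-{[tert-butyl(dimethyl)silyl]oxy}-5,5,8a-trimethyl-2-methylidenedecahydronaphthalen-1-yl]-3-methylpentanoate F7. Epoxidation (mCPBA, NaHCO3, CH2Cl2) should give methyl (3R)-5-[(1S,4aS,6R,8aR)-6-{[tert-butyl(dimethyl)silyl]oxy}-5,5,8a-trimethyloctahydro-1H-spiro[naphthalene-2,2'-oxiran]-1-yl]-3-methylpentanoate F8 (configuration at the spiro carbon not controlled). Base-induced isomerisation of the epoxide to the allylic alcohol (diethylaluminium 2,2,6,6-tetramethylpiperidide, toluene, 0 °C), which removes a C7 hydrogen, gives 21, where the route is rejoined.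

**Further compounds**
F1 | step 8 | methyl (3R)-5-[(1S,6S)-2,2-dimethoxy-6-methyl-5-oxocyclohexyl]-3-methylpentanoate | COC(=O)C[C@H](C)CC[C@@H]1C(OC)(OC)CCC(=O)[C@H]1C
F2 | step 8 | methyl (3R)-5-[(1S,8aS)-2,2-dimethoxy-5,8a-dimethyl-6-oxo-1,2,3,4,6,7,8,8a-octahydronaphthalen-1-yl]-3-methylpentanoate | COC(=O)C[C@H](C)CC[C@@H]1C(OC)(OC)CCC2=C(C)C(=O)CC[C@@]12C
F3 | step 5 | methyl (3R)-5-[(1S,6S)-2,2-dimethoxy-6-methyl-5-oxo-6-(prop-2-en-1-yl)cyclohex-3-en-1-yl]-3-methylpentanoate | COC(=O)C[C@H](C)CC[C@@H]1C(OC)(OC)C=CC(=O)[C@@]1(C)CC=C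
F4 | step 5 | methyl (3R)-5-[(1S,6S)-2,2-dimethoxy-6-methyl-6-(prop-2-en-1-yl)-5-{[(trifluoromethyl)sulfonyl]oxy}cyclohex-4-en-1-yl]-3-methylpentanoate | COC(=O)C[C@H](C)CC[C@@H]1C(OC)(OC)CC=C(OS(=O)(=O)C(F)(F)F)[C@@]1(C)CC=C
F5 | step 5 | methyl (3R)-5-[(1S,6S)-6-(3-hydroxypropyl)-2,2-dimethoxy-6-methyl-5-{[(trifluoromethyl)sulfonyl]oxy}cyclohex-4-en-1-yl]-3-methylpentanoate | COC(=O)C[C@H](C)CC[C@@H]1C(OC)(OC)CC=C(OS(=O)(=O)C(F)(F)F)[C@@]1(C)CCCO
F6 | step 5 | methyl (3R)-5-[(1S,6S)-2,2-dimethoxy-6-methyl-6-(3-oxopropyl)-5-{[(trifluoromethyl)sulfonyl]oxy}cyclohex-4-en-1-yl]-3-methylpentanoate | COC(=O)C[C@H](C)CC[C@@H]1C(OC)(OC)CC=C(OS(=O)(=O)C(F)(F)F)[C@@]1(C)CCC=O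
F7 | step 13 | methyl (3R)-5-[(1R,4aS,6R,8aS)-6-{[tert-butyl(dimethyl)silyl]oxy}-5,5,8a-trimethyl-2-methylidenedecahydronaphthalen-1-yl]-3-methylpentanoate | COC(=O)C[C@H](C)CC[C@@H]1C(=C)CC[C@@H]2C(C)(C)[C@H](O[Si](C)(C)C(C)(C)C)CC[C@@]12C
F8 | step 13 | methyl (3R)-5-[(1S,4aS,6R,8aR)-6-{[tert-butyl(dimethyl)silyl]oxy}-5,5,8a-trimethyloctahydro-1H-spiro[naphthalene-2,2'-oxiran]-1-yl]-3-methylpentanoate | COC(=O)C[C@H](C)CC[C@@H]1C2(CO2)CC[C@@H]3C(C)(C)[C@H](O[Si](C)(C)C(C)(C)C)CC[C@@]13C
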